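**Retrosynthetic overview**
- Target ⇒ ester C–O bond: (5S,6S)-5-hydroxy-6-[(E)-propenyl]-5,6-dihydropyran-2-one (phomalactone) + (2E,4E,6S)-4,6-dimethyldodeca-2,4-dienoic acid.
- The dihydropyranone is the only ring that is built; it is closed in the penultimate step by ring-closing metathesis of the mono-acrylate of C2-symmetric (2E,4S,5S,6E)-octa-2,6-diene-4,5-diol.
- Diene-diol ⇒ acetonide of L-tartaric acid: both carboxyl carbons are exchanged for (E)-propenyl in one visible-light nickel/iridium double decarboxylative alkenylation (key C–C bonds; the trans-dioxolane relays the L-threo configuration).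
- Dienoic acid ⇒ Doebner–Knoevenagel and Wittig homologation of (S)-2-methyloctanal ⇒ Roche-ester-derived (R)-3-bromo-2-methylpropan-1-ol + pentyl Grignard reagent.

Assumption: the SMILES is read as the cis-(5S,6S) lactone acylated by the (2E,4E,6S) acid, and trans-1-bromopropene and (R)-3-bromo-2-methylpropan-1-ol are taken as catalogue chemicals.

**Route**

Step 1
Reactants: 1 (R)-3-bromo-2-methylpropan-1-ol; 2 pentylmagnesium bromide
Product: 3 (S)-2-methyloctan-1-ol
Conditions: 2 (3.0 equiv), Li2CuCl4 (5 mol%), THF, −78 → 0 °C; aq NH4Cl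
Reagents that add atoms: pentylmagnesium bromide (2), CCCCC[Mg]Br
Why: Copper-catalysed (Kochi-type) alkyl–alkyl cross-coupling in which the first equivalent of 2 only deprotonates the hydroxyl and the cuprate then displaces the primary bromide, so the bought stereocentre is untouched (R becomes S only through the change in CIP ranks).

Step 2
Reactants: 3 (S)-2-methyloctan-1-ol; 4 2-(triphenylphosphoranylidene)propanal
Product: 6 (2E,4S)-2,4-dimethyldec-2-enal, via (S)-2-methyloctanal 5 (not isolated)
Conditions: TEMPO (2 mol%), KBr (10 mol%), NaOCl (1.1 equiv), NaHCO3, CH2Cl2/H2O, 0 °C; organic phase dried, then 4 (1.3 equiv), PhMe, 90 °C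
Reagents that add atoms: 2-(triphenylphosphoranylidene)propanal (4), CC(C=O)=P(c1ccccc1)(c1ccccc1)c1ccccc1
Why: Anelli (TEMPO/NaOCl) oxidation gives the α-branched aldehyde under buffered, non-enolising conditions, and Wittig olefination with the stabilised formyl ylide then gives the (E)-trisubstituted enal under thermodynamic control, C4 being the bought stereocentre.

Step 3
Reactants: 6 (2E,4S)-2,4-dimethyldec-2-enal; 7 malonic acid
Product: 8 (2E,4E,6S)-4,6-dimethyldodeca-2,4-dienoic acid
Conditions: 7 (2.0 equiv), pyridine, 90 °C; then aq HCl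
Reagents that add atoms: malonic acid (7), OC(=O)CC(O)=O
Why: Knoevenagel condensation with decarboxylation in the flask (Doebner modification) gives the (E)-acrylic acid directly, and pyridine alone is used (no secondary amine) so that no dienamine can form through the γ-stereocentre.

Step 4
Reactants: 9 dimethyl (4R,5R)-2,2-dimethyl-1,3-dioxolane-4,5-dicarboxylate; 10 (E)-1-bromoprop-1-ene
Product: 13 (4S,5S)-2,2-dimethyl-4,5-di[(E)-prop-1-en-1-yl]-1,3-dioxolane, via dicesium dicarboxylate 11 (not isolated), via cesium monopropenyl carboxylate 12 (not isolated)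
Conditions: CsOH·H2O (2.0 equiv), MeOH/H2O, rt, evaporate and dry; then 10 (5 equiv), Ir[dF(CF3)ppy]2(dtbbpy)PF6 (2 mol%), NiCl2(dme) (10 mol%), 4,4'-di-tert-butyl-2,2'-bipyridine (12 mol%), DMSO, 450 nm LEDs, 25 °C
Reagents that add atoms: (E)-1-bromoprop-1-ene (10), C/C=C/Br
Why: Proposed new method: a twofold nickel/iridium metallaphotoredox decarboxylative alkenylation of a vicinal α,α'-dioxy dicarboxylate in one flask, in which photoexcited trivalent iridium oxidises each cesium carboxylate in turn, loss of CO2 gives a 1,3-dioxolan-4-yl radical, this is captured by the (E)-propenylnickel bromide formed from 10 and zerovalent nickel, and reductive elimination from trivalent nickel forms the C–C bond anti to the substituent on the neighbouring ring carbon, so the first propenyl enters trans to the remaining bought centre and the second trans to the first, rebuilding the L-threo arrangement as (4S,5S) with retention of alkene geometry; the closest known reactions are the single decarboxylative vinylation of α-oxy acids with vinyl halides under nickel/photoredox catalysis and the stepwise nickel-catalysed decarboxylative couplings of tartrate-derived redox-active esters.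

Step 5
Reactants: 13 (4S,5S)-2,2-dimethyl-4,5-di[(E)-prop-1-en-1-yl]-1,3-dioxolane
Product: 14 (2E,4S,5S,6E)-octa-2,6-diene-4,5-diol
Conditions: AcOH/H2O (4:1), 45 °C
Reagents that add atoms: none
Why: Acid hydrolysis of the isopropylidene acetal under conditions mild enough to leave the two allylic carbinol centres and the (E)-alkenes untouched.

Step 6
Reactants: 14 (2E,4S,5S,6E)-octa-2,6-diene-4,5-diol; 15 acryloyl chloride
Product: 16 (2E,4S,5S,6E)-5-hydroxyocta-2,6-dien-4-yl prop-2-enoate
Conditions: 15 (1.05 equiv), Me2SnCl2 (5 mol%), K2CO3 (2.0 equiv), THF, 0 °C → rt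
Reagents that add atoms: acryloyl chloride (15), C=CC(Cl)=O
Why: Tin-catalysed mono-acylation of a 1,2-diol through its dimethylstannylene acetal; the two hydroxyls are homotopic by C2 symmetry, so one mono-ester results and 1,2-acyl migration is degenerate.

Step 7
Reactants: 16 (2E,4S,5S,6E)-5-hydroxyocta-2,6-dien-4-yl prop-2-enoate
Product: 17 (5S,6S)-5-hydroxy-6-[(E)-prop-1-en-1-yl]-5,6-dihydro-2H-pyran-2-one (phomalactone)
Conditions: RuCl2(=CHPh)(PCy3)(H2IMes) (second-generation Grubbs catalyst, 5 mol%), 1,4-benzoquinone (10 mol%), CH2Cl2 (5 mM), 40 °C, Ar sparge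
Reagents that add atoms: none
Why: Ring-closing metathesis in which the carbene forms fastest at the propenyl group next to the free hydroxyl and closes onto the acrylate to the six-membered (Z)-enoate lactone with loss of propene, the five-membered closure through the other propenyl being slower; no stereocentre is touched, so the L-threo diol gives the cis-(5S,6S) ring.

Step 8
Reactants: 17 (5S,6S)-5-hydroxy-6-[(E)-prop-1-en-1-yl]-5,6-dihydro-2H-pyran-2-one; 8 (2E,4E,6S)-4,6-dimethyldodeca-2,4-dienoic acid
Product: 18 (2S,3S)-6-oxo-2-[(E)-prop-1-en-1-yl]-3,6-dihydro-2H-pyran-3-yl (2E,4E,6S)-4,6-dimethyldodeca-2,4-dienoate (CNP0240957.1)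
Conditions: DCC (1.2 equiv), DMAP (10 mol%), CH2Cl2, 0 °C → rt
Reagents that add atoms: none
Why: Steglich esterification acylates the C5 hydroxyl without breaking its C–O bond (retention), and the mild conditions leave the lactone and the (E,E)-dienoate unchanged.

**Compound list**
1 | (R)-3-bromo-2-methylpropan-1-ol | C[C@H](CO)CBr | starting material
2 | pentylmagnesium bromide | CCCCC[Mg]Br | starting material
3 | (S)-2-methyloctan-1-ol | C[C@H](CO)CCCCCC | intermediate
4 | 2-(triphenylphosphoranylidene)propanal | CC(C=O)=P(c1ccccc1)(c1ccccc1)c1ccccc1 | starting material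
5 | (S)-2-methyloctanal | C[C@H](C=O)CCCCCC | intermediate
6 | (2E,4S)-2,4-dimethyldec-2-enal | O=C/C(C)=C/[C@@H](C)CCCCCC | intermediate
7 | malonic acid | OC(=O)CC(O)=O | starting material
8 | (2E,4E,6S)-4,6-dimethyldodeca-2,4-dienoic acid | OC(=O)/C=C/C(C)=C/[C@@H](C)CCCCCC | intermediate
9 | dimethyl (4R,5R)-2,2-dimethyl-1,3-dioxolane-4,5-dicarboxylate (acetonide of dimethyl L-tartrate) | COC(=O)[C@@H]1OC(C)(C)O[C@H]1C(=O)OC | starting material
10 | (E)-1-bromoprop-1-ene | C/C=C/Br | starting material
11 | dicesium (4R,5R)-2,2-dimethyl-1,3-dioxolane-4,5-dicarboxylate | [Cs+].[Cs+].[O-]C(=O)[C@@H]1OC(C)(C)O[C@H]1C([O-])=O | intermediate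
12 | cesium (4R,5S)-2,2-dimethyl-5-[(E)-prop-1-en-1-yl]-1,3-dioxolane-4-carboxylate | [Cs+].C/C=C/[C@@H]1OC(C)(C)O[C@H]1C([O-])=O | intermediate
13 | (4S,5S)-2,2-dimethyl-4,5-di[(E)-prop-1-en-1-yl]-1,3-dioxolane | C/C=C/[C@@H]1OC(C)(C)O[C@H]1/C=C/C | intermediate
14 | (2E,4S,5S,6E)-octa-2,6-diene-4,5-diol | C/C=C/[C@H](O)[C@@H](O)/C=C/C | intermediate
15 | acryloyl chloride (prop-2-enoyl chloride) | C=CC(Cl)=O | starting material
16 | (2E,4S,5S,6E)-5-hydroxyocta-2,6-dien-4-yl prop-2-enoate | C/C=C/[C@H](OC(=O)C=C)[C@@H](O)/C=C/C | intermediate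
17 | (5S,6S)-5-hydroxy-6-[(E)-prop-1-en-1-yl]-5,6-dihydro-2H-pyran-2-one (phomalactone; OH and propenyl cis) | C/C=C/[C@@H]1OC(=O)C=C[C@@H]1O | intermediate
18 | (2S,3S)-6-oxo-2-[(E)-prop-1-en-1-yl]-3,6-dihydro-2H-pyran-3-yl (2E,4E,6S)-4,6-dimethyldodeca-2,4-dienoate | C/C=C/[C@@H]1OC(=O)C=C[C@@H]1OC(=O)/C=C/C(C)=C/[C@@H](C)CCCCCC | target

**Step count**
Total: 8 steps. Longest linear sequence: 5 steps (steps 4–8, from 9); the acid arm is 3 steps (steps 1–3) and joins at step 8.

**Three steps most likely to fail**

Step 4 (the proposed new step).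
- The vicinal dicarboxylate may sequester nickel.
- The α-oxy radical may be oxidised to the oxocarbenium ion and lose the second CO2 to give 2,2-dimethyl-1,3-dioxole.
- Every cis event in the first coupling is carried by the second coupling into the enantiomer of 13, so its ee is 2s − 1, where s is the trans fraction per coupling. A trans preference of 20:1 or better, as expected for these radicals, gives about 90% ee or better; the remainder shows up in 18 as a diastereomer.
- A degenerate 1,2-propenyl shift in the second radical would have the same effect.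
- Fallback with known chemistry, from 9 and back at 13, leaving both bought stereocentres untouched: LiAlH4 in THF reduces 9 to (4S,5S)-2,2-dimethyl-1,3-dioxolane-4,5-dimethanol F1 (also a catalogue compound). Swern oxidation ((COCl)2, DMSO, Et3N, CH2Cl2, −78 °C) gives (4R,5R)-2,2-dimethyl-1,3-dioxolane-4,5-dicarbaldehyde F2, which is not isolated. It is added to the anion of 5-(ethylsulfonyl)-1-phenyl-1H-tetrazole (KN(SiMe3)2, DME, −60 °C → rt) for a double (E)-selective Julia–Kocienski olefination that gives 13.

Step 7 (ring-closing metathesis).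
- Closure through the other propenyl group would give the five-membered butenolide.
- Methylidene exchange may cut the remaining propenyl down to vinyl.
- Ruthenium hydrides may isomerise the free allylic alcohol to a ketone.
- Fallback, from 16 and back at 18, with the ring closed last on a substrate without free hydroxyl: 16 is esterified with 8 (DCC, DMAP, CH2Cl2, 0 °C) to (2E,4S,5S,6E)-5-(prop-2-enoyloxy)octa-2,6-dien-4-yl (2E,4E,6S)-4,6-dimethyldodeca-2,4-dienoate F3. Ring-closing metathesis of F3 with RuCl2(=CH-C6H4-2-OiPr)(H2IMes) (second-generation Hoveyda–Grubbs catalyst) in PhMe at 60 °C gives 18 directly, bypassing 17. The acrylate is a far better metathesis partner than the β-substituted dienoate.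

Step 2 (oxidation and Wittig olefination).
- The slow, hot reaction of the α-branched aldehyde 5 with the weakly reactive formyl ylide may allow partial epimerisation.
- The enal may condense a second time with the ylide.
- Fallback, from 3 and back at 6, with the olefination done at the ester oxidation level at low temperature: 3 is oxidised to 5 as before, and 5 is treated at 0 °C → rt with ethyl 2-(triphenylphosphoranylidene)propanoate in CH2Cl2 to give ethyl (2E,4S)-2,4-dimethyldec-2-enoate F4. Reduction with iBu2AlH (CH2Cl2, −78 °C) gives (2E,4S)-2,4-dimethyldec-2-en-1-ol F5, and oxidation with MnO2 (CH2Cl2, rt) gives 6.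

**Further compounds**
F1 | step 4 | (4S,5S)-2,2-dimethyl-1,3-dioxolane-4,5-dimethanol | OC[C@@H]1OC(C)(C)O[C@H]1CO
F2 | step 4 | (4R,5R)-2,2-dimethyl-1,3-dioxolane-4,5-dicarbaldehyde | O=C[C@@H]1OC(C)(C)O[C@H]1C=O
F3 | step 7 | (2E,4S,5S,6E)-5-(prop-2-enoyloxy)octa-2,6-dien-4-yl (2E,4E,6S)-4,6-dimethyldodeca-2,4-dienoate | C/C=C/[C@H](OC(=O)C=C)[C@@H](OC(=O)/C=C/C(C)=C/[C@@H](C)CCCCCC)/C=C/C
F4 | step 2 | ethyl (2E,4S)-2,4-dimethyldec-2-enoate | CCOC(=O)/C(C)=C/[C@@H](C)CCCCCC
F5 | step 2 | (2E,4S)-2,4-dimethyldec-2-en-1-ol | OC/C(C)=C/[C@@H](C)CCCCCC
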